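## The problem

Target 14 is a 1H-pyrrole in which every ring carbon is substituted: C2 and C5 carry 3,5-dibromo-4-hydroxybenzoyl groups and C3 and C4 carry 3,5-dibromo-4-hydroxyphenyl rings. A mirror plane through N1 and the midpoint of C3–C4 makes the two halves identical, so each operation can be run in both directions at once. There is no stereocentre; the task is one of connectivity and order of events around a crowded core, where each C2/C5 carbonyl sits between the ring nitrogen and an aryl ring. The eight C–Br bonds would not survive the organolithium and Grignard reagents needed to build the skeleton, but they lie exactly at the positions the phenols activate, so bromine should enter last by electrophilic substitution. The four phenols and the N–H are acidic and must be masked while carbanions are used, and the group on nitrogen must also keep N1 from adding to an electrophile held at the C2 carbonyl. The diaryl ketones have to be formed without over-addition. The feature that opens the key step is the pattern of each aroyl ring before bromination: C1' bears the ketone, C4' the hydroxyl, and C2', C3', C5' and C6' only hydrogen. A ring of this kind results when the two sp carbons of a terminal alkynyl ketone (C1', C2') take up the four carbons of a 1-methoxy-3-silyloxybutadiene (C3'–C6') and the adduct loses methanol.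

## Retrosynthesis

**14 to 13.** The eight C–Br bonds are cut first. Each lies ortho to a phenolic hydroxyl whose para position is blocked, and the pyrrole has no free carbon, so one electrophilic bromination of tetraphenol 13 can place all of them without a directing device. Removing bromine more than halves the mass and leaves a precursor with no group sensitive to carbanions. The forward step only has to reach completion at all eight sites.

**13 to 11.** The two O–H bonds of the C3/C4 rings are reconnected to methyl and the N–H bond to a 2-(trimethylsilyl)ethoxymethyl (SEM) group, giving 11. Methyl ethers come in with the cheapest starting material and survive every step. SEM withstands a Grignard reagent and heat, yet should fall to the same Lewis acid that cleaves the methyl ethers, so one operation unmasks everything. A benzyl group on nitrogen would be hard to remove from a pyrrole and a carbamate would be attacked by the acetylide. The two phenols of the aroyl rings stay free in 11 because the next cut delivers them that way.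

**11 to 7 and 8.** In each 4-hydroxybenzoyl ring the bonds C2'–C3' and C1'–C6' are cut, four C–C bonds and two benzene rings in all. This leads back to bis(ynone) 7 and two molecules of diene 8. Compared with cutting the ketone–aryl bonds (an aryl nucleophile on an acid derivative), this cut builds the ring with the para oxygen already in place and free. It therefore distinguishes the aroyl phenols from the C3/C4 anisyl ethers without extra steps. Precursor 7 is much simpler: two three-carbon acyl arms replace two aryl ketones. The forward reaction must give the para regiochemistry at both ynones, aromatise cleanly, and leave the nitrogen substituent untouched.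

**7 to 5 and 6.** The two C(O)–C(sp) bonds are cut to give bis(N-methoxy-N-methylamide) 5 and two molecules of acetylide 6. An acid chloride or ester would risk double addition at so electrophilic a product as an ynone. The chelated tetrahedral intermediate of the Weinreb amide holds the ketone back until work-up. The forward step needs a small nucleophile to reach two hindered amides and a quench that does not let the released amine add to the ynone.

**5 to 4 to 3.** The N–CH2 bond of the SEM group and the two amide C–N bonds are cut, leading through NH diamide 4 to diacid 3. Amidation comes before N-alkylation because the free acids would otherwise be esterified by the alkylating agent. The N–H flanked by two carbonyls is acidic enough for clean N-alkylation.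

**3 to 1.** The pyrrole is opened at both C–N bonds and the C3–C4 bond, giving two molecules of arylpyruvic acid 1 through 1,4-diketone 2. Each molecule of 1 supplies one half of the ring: its benzylic carbon becomes C3 or C4, its keto carbon C2 or C5, and its carboxyl group the handle on that carbon. The symmetry of 3 means the oxidative dimerisation of one enolate sets all ring carbons with both aryl groups and both carboxyl handles in place. There is no regiochemical question, and the pyrrole is made in one flask from a purchasable acid. The forward step requires enolate homocoupling to outrun aldol self-condensation, and Paal–Knorr closure by the nitrogen reagent of step 1.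

## Roads not taken

**Alternative 1:** The pyrrole would be cut at N1–C5 and C3–C4. This gives amino diketone A1 (2-amino-1,3-bis(4-methoxyphenyl)propane-1,3-dione, handled as a salt) and benzyl 1,2-diketone A2 (1,3-bis(4-methoxyphenyl)propane-1,2-dione). A Knorr condensation in buffered acid would join the nitrogen of A1 to the benzyl-side carbonyl of A2, and the enamine carbon would then attack an aroyl carbonyl of A1. The product is 2,5-bis(4-methoxybenzoyl)-3,4-bis(4-methoxyphenyl)-1H-pyrrole A3.
- Merits: it is convergent, needs no protecting group on nitrogen, and leaves only demethylation and bromination after A3. On paper it is two or three steps shorter than the chosen plan.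
- Weak points: A1 is an α-amino-1,3-diketone, prone to self-condensation and to acid-promoted loss of an aroyl group, the usual fate of such acyl groups in Knorr-type closures. The methylene of A2 is activated only by an aryl ring and must attack a hindered, methoxy-deactivated aryl ketone. Condensation at the wrong carbonyl of A2 would divert material to six-membered products. Neither A1 nor A2 is purchasable, so part of the step advantage is lost.
- Comparison: alternative 1 is better in step count and protecting-group economy. The chosen plan sets against this a pyrrole formation with no regiochemical choice and close precedent for each step, whereas the Knorr step with a non-activated methylene partner is the least supported link of alternative 1.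

**Alternative 2:** The four bonds flanking the two ketone carbons would be cut. N-Boc diiodide A4 (tert-butyl 2,5-diiodo-3,4-bis(4-methoxyphenyl)pyrrole-1-carboxylate) and two molecules of boronic acid A5 (4-methoxyphenylboronic acid) would be joined by a double carbonylative Suzuki coupling with PdCl2(PPh3)2 under carbon monoxide. The product is tert-butyl 2,5-bis(4-methoxybenzoyl)-3,4-bis(4-methoxyphenyl)pyrrole-1-carboxylate A6.
- Merits: both carbonyls and both aryl groups are installed in one step, and any arylboronic acid could be used. As a platform for analogues it is better than the chosen plan, whose benzannulation delivers only the 4-hydroxy pattern.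
- Weak points: A4 would itself come from diacid 3 by decarboxylation, N-acylation and iodination, so the route is no shorter. 2,5-Diiodopyrroles are light- and acid-sensitive. Carbonyl insertion at an electron-rich, doubly flanked pyrrolyl–palladium centre competes with direct transmetalation, so at each of two sites ketone and biaryl formation compete and mixtures result. The activated N-Boc group may be lost under basic coupling conditions.
- Comparison: the chosen plan forms the pyrrole–carbonyl bond by a Weinreb reaction that cannot skip the carbonyl and needs no pressure equipment. It has to accept a sensitive terminal ynone in exchange.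

**Alternative 3:** The pyrrole would be cut at C2–C3 and C4–C5. This gives 4,4'-dimethoxybenzil A7 and N-(4-methoxybenzyl)bis(4-methoxyphenacyl)amine A8. A Hinsberg-type double aldol condensation with NaOMe in methanol would give 1-(4-methoxybenzyl)-2,5-bis(4-methoxybenzoyl)-3,4-bis(4-methoxyphenyl)pyrrole A9.
- Merits: the whole carbon skeleton is made in one step from a purchasable diketone and an amine available in one alkylation. If a single Lewis-acid step removed the four methyl ethers and the N-benzyl group, the route would be about four steps, clearly shorter than the seven chosen here.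
- Weak points: the Hinsberg condensation is best established for iminodiacetic esters. The α-amino ketone A8 can self-condense, and two dehydrations must occur at a very crowded ring. Everything then depends on removing a benzylic group from a pyrrole nitrogen, which releases a benzylic cation next to four electron-rich phenol rings. If that removal fails the route ends at an N-substituted compound.
- Comparison: alternative 3 wins on step economy. The chosen plan sets against this a nitrogen group with two independent modes of removal (Lewis acid or fluoride) that release no carbon cation able to alkylate the phenol rings, and ring-forming steps that follow well-trodden reaction types.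

Key step: step 5

Assumption: 1, 6 (as a THF solution) and 8 are purchased; step 1 joins two molecules of 1 and step 5 consumes two molecules of 8; 2, 9 and the fallback diol F3 are diastereomer mixtures whose stereocentres disappear in the next operation, so they are drawn without configuration.

## Steps

Step 1
Reactants: 1 4-methoxyphenylpyruvic acid [3-(4-methoxyphenyl)-2-oxopropanoic acid]; 1 4-methoxyphenylpyruvic acid (second molecule)
Product: 3 3,4-bis(4-methoxyphenyl)-1H-pyrrole-2,5-dicarboxylic acid, via 3,4-bis(4-methoxyphenyl)-2,5-dioxohexanedioic acid 2 (not isolated)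
Conditions: n-BuLi (2 equiv per acid), THF, −78 °C; I2 (0.5 equiv per acid), −78 °C → rt; then 25% aq NH3, rt; HCl work-up
Reagents that add atoms: ammonia, N
Why: Two molecules of the largely enolic acid 1 are each deprotonated twice to the carboxylate enolate, and iodine-mediated oxidative homocoupling of the two enolates joins their benzylic carbons, forming the C3–C4 bond of the twenty-carbon 1,4-diketone 2. Ammonia then closes the ring by Paal–Knorr condensation with loss of two molecules of water, a known one-flask route from arylpyruvic acids to 3,4-diarylpyrrole-2,5-dicarboxylic acids; both diastereomers of 2 converge on the aromatic product.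

Step 2
Reactants: 3 3,4-bis(4-methoxyphenyl)-1H-pyrrole-2,5-dicarboxylic acid
Product: 4 N2,N5-dimethoxy-N2,N5-dimethyl-3,4-bis(4-methoxyphenyl)-1H-pyrrole-2,5-dicarboxamide
Conditions: MeNHOMe·HCl, EDC·HCl, HOBt, i-Pr2NEt, DMF, 0 °C → rt
Reagents that add atoms: N,O-dimethylhydroxylamine hydrochloride, CNOC.Cl
Why: Carbodiimide/HOBt amide coupling to the bis(Weinreb amide); the pyrrole nitrogen is non-nucleophilic and flanked on both sides, so only the hydroxylamine nitrogen is acylated.

Step 3
Reactants: 4 N2,N5-dimethoxy-N2,N5-dimethyl-3,4-bis(4-methoxyphenyl)-1H-pyrrole-2,5-dicarboxamide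
Product: 5 N2,N5-dimethoxy-N2,N5-dimethyl-3,4-bis(4-methoxyphenyl)-1-{[2-(trimethylsilyl)ethoxy]methyl}pyrrole-2,5-dicarboxamide
Conditions: NaH, DMF, 0 °C; SEMCl, 0 °C → rt
Reagents that add atoms: 2-(trimethylsilyl)ethoxymethyl chloride, C[Si](C)(C)CCOCCl
Why: The N–H between two carboxamides is acidic; its sodium salt undergoes N-alkylation with the highly reactive α-chloro ether, a standard SEM protection of an acylpyrrole.

Step 4
Reactants: 5 N2,N5-dimethoxy-N2,N5-dimethyl-3,4-bis(4-methoxyphenyl)-1-{[2-(trimethylsilyl)ethoxy]methyl}pyrrole-2,5-dicarboxamide; 6 ethynylmagnesium bromide; 6 ethynylmagnesium bromide (second molecule)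
Product: 7 1,1'-[3,4-bis(4-methoxyphenyl)-1-{[2-(trimethylsilyl)ethoxy]methyl}pyrrole-2,5-diyl]bis(prop-2-yn-1-one)
Conditions: HC≡CMgBr (6 equiv), THF, 0 °C → rt; inverse quench into cold 1 M HCl
Reagents that add atoms: none
Why: Weinreb ketone synthesis: the five-membered magnesium chelate stops at the mono-adduct and keeps each ynone masked until the quench. The small acetylide reaches the hindered amides, and pouring into cold acid protonates the released N,O-dimethylhydroxylamine before it can add to the ynone in conjugate fashion.

Step 5
Reactants: 7 1,1'-[3,4-bis(4-methoxyphenyl)-1-{[2-(trimethylsilyl)ethoxy]methyl}pyrrole-2,5-diyl]bis(prop-2-yn-1-one); 8 (E)-1-methoxy-3-(trimethylsilyloxy)buta-1,3-diene; 8 (E)-1-methoxy-3-(trimethylsilyloxy)buta-1,3-diene (second molecule)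
Product: 11 2,5-bis(4-hydroxybenzoyl)-3,4-bis(4-methoxyphenyl)-1-{[2-(trimethylsilyl)ethoxy]methyl}pyrrole, via bis(cyclohexadiene) cycloadduct 9 (not isolated), via bis(aryl trimethylsilyl ether) 10 (not isolated)
Conditions: 8 (6 equiv), toluene, 100 °C; then 1 M HCl, THF, 0 °C → rt
Reagents that add atoms: none
Why: Each terminal ynone of 7 is an electron-poor dienophile, and one molecule of the electron-rich diene 8 adds to each in a concerted but asynchronous Diels–Alder (4+2) cycloaddition; the closest known reaction type is the benzannulation of alkynyl ketones and propiolates with 1-methoxy-3-silyloxybutadienes to give 4-acylphenols. Each new benzene ring is closed by cycloaddition, with both ring bonds formed in the same event (C2'–C3' from the diene CH2 terminus to the ynone β-carbon, C1'–C6' from the methoxy-bearing terminus to the α-carbon), giving 1,4-cyclohexadiene 9. Thermal loss of methanol across C6' and C3' aromatises each ring to aryl silyl ether 10, and the acidic work-up cleaves the O–Si bonds to phenol 11. The methoxy-bearing carbons of 9 are transient stereocentres that vanish on aromatisation, so no stereocontrol is required. The selectivity needed is regiochemical: the largest HOMO coefficient of 8 is on its CH2 terminus and the largest LUMO coefficient of the ynone on the β-carbon, which puts the oxygen-bearing carbon para to the acyl group. Chemoselectivity for C≡C over C=O is secured by working without a Lewis acid. The SEM group keeps N1 from adding 5-endo-dig to the ynone and removes the acidic N–H that would protonate the diene; the anisyl ethers and the SEM group are inert to heat and to brief dilute acid.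

Step 6
Reactants: 11 2,5-bis(4-hydroxybenzoyl)-3,4-bis(4-methoxyphenyl)-1-{[2-(trimethylsilyl)ethoxy]methyl}pyrrole
Product: 13 2,5-bis(4-hydroxybenzoyl)-3,4-bis(4-hydroxyphenyl)-1H-pyrrole, via N-hydroxymethyl tetraphenol 12 (not isolated)
Conditions: BBr3 (10 equiv), CH2Cl2, −78 °C → rt; H2O; then aq NH3, MeOH, rt
Reagents that add atoms: none
Why: BBr3 cleaves the aryl methyl ethers and triggers fragmentation of the SEM ether (loss of ethene and bromotrimethylsilane, the latter hydrolysed on work-up) to the N-hydroxymethyl compound 12. Compound 12 releases formaldehyde in aqueous ammonia because the 2,5-diacylpyrrolide is a good leaving group; ammonia also traps the formaldehyde, and the diaryl ketones are inert throughout.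

Step 7
Reactants: 13 2,5-bis(4-hydroxybenzoyl)-3,4-bis(4-hydroxyphenyl)-1H-pyrrole
Product: 14 2,5-bis(3,5-dibromo-4-hydroxybenzoyl)-3,4-bis(3,5-dibromo-4-hydroxyphenyl)-1H-pyrrole
Conditions: Br2 (8.5 equiv), AcOH, rt
Reagents that add atoms: bromine, BrBr
Why: Electrophilic aromatic bromination; the eight positions ortho to the four hydroxyls are strongly activated, the para positions are blocked and the pyrrole has no free carbon, so substitution should stop at the octabromide.

## Compound list

1 | 4-methoxyphenylpyruvic acid [3-(4-methoxyphenyl)-2-oxopropanoic acid] | COc1ccc(CC(=O)C(O)=O)cc1 | starting material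
2 | 3,4-bis(4-methoxyphenyl)-2,5-dioxohexanedioic acid (diastereomer mixture, as its lithium salt in the flask) | OC(=O)C(=O)C(c1ccc(OC)cc1)C(c1ccc(OC)cc1)C(=O)C(O)=O | intermediate
3 | 3,4-bis(4-methoxyphenyl)-1H-pyrrole-2,5-dicarboxylic acid | OC(=O)c1[nH]c(C(O)=O)c(-c2ccc(OC)cc2)c1-c1ccc(OC)cc1 | intermediate
4 | N2,N5-dimethoxy-N2,N5-dimethyl-3,4-bis(4-methoxyphenyl)-1H-pyrrole-2,5-dicarboxamide | CON(C)C(=O)c1[nH]c(C(=O)N(C)OC)c(-c2ccc(OC)cc2)c1-c1ccc(OC)cc1 | intermediate
5 | N2,N5-dimethoxy-N2,N5-dimethyl-3,4-bis(4-methoxyphenyl)-1-{[2-(trimethylsilyl)ethoxy]methyl}pyrrole-2,5-dicarboxamide | CON(C)C(=O)c1c(-c2ccc(OC)cc2)c(-c2ccc(OC)cc2)c(C(=O)N(C)OC)n1COCC[Si](C)(C)C | intermediate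
6 | ethynylmagnesium bromide | C#C[Mg]Br | starting material
7 | 1,1'-[3,4-bis(4-methoxyphenyl)-1-{[2-(trimethylsilyl)ethoxy]methyl}pyrrole-2,5-diyl]bis(prop-2-yn-1-one) | C#CC(=O)c1c(-c2ccc(OC)cc2)c(-c2ccc(OC)cc2)c(C(=O)C#C)n1COCC[Si](C)(C)C | intermediate
8 | (E)-1-methoxy-3-(trimethylsilyloxy)buta-1,3-diene | CO/C=C/C(=C)O[Si](C)(C)C | starting material
9 | 2,5-bis{[6-methoxy-4-(trimethylsilyloxy)cyclohexa-1,4-dien-1-yl]carbonyl}-3,4-bis(4-methoxyphenyl)-1-{[2-(trimethylsilyl)ethoxy]methyl}pyrrole (diastereomer mixture) | COC1C=C(O[Si](C)(C)C)CC=C1C(=O)c1c(-c2ccc(OC)cc2)c(-c2ccc(OC)cc2)c(C(=O)C2=CCC(O[Si](C)(C)C)=CC2OC)n1COCC[Si](C)(C)C | intermediate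
10 | 3,4-bis(4-methoxyphenyl)-2,5-bis[4-(trimethylsilyloxy)benzoyl]-1-{[2-(trimethylsilyl)ethoxy]methyl}pyrrole | C[Si](C)(C)Oc1ccc(cc1)C(=O)c1c(-c2ccc(OC)cc2)c(-c2ccc(OC)cc2)c(C(=O)c2ccc(O[Si](C)(C)C)cc2)n1COCC[Si](C)(C)C | intermediate
11 | 2,5-bis(4-hydroxybenzoyl)-3,4-bis(4-methoxyphenyl)-1-{[2-(trimethylsilyl)ethoxy]methyl}pyrrole | O=C(c1ccc(O)cc1)c1c(-c2ccc(OC)cc2)c(-c2ccc(OC)cc2)c(C(=O)c2ccc(O)cc2)n1COCC[Si](C)(C)C | intermediate
12 | 1-(hydroxymethyl)-2,5-bis(4-hydroxybenzoyl)-3,4-bis(4-hydroxyphenyl)pyrrole | O=C(c1ccc(O)cc1)c1c(-c2ccc(O)cc2)c(-c2ccc(O)cc2)c(C(=O)c2ccc(O)cc2)n1CO | intermediate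
13 | 2,5-bis(4-hydroxybenzoyl)-3,4-bis(4-hydroxyphenyl)-1H-pyrrole | O=C(c1ccc(O)cc1)c1[nH]c(C(=O)c2ccc(O)cc2)c(-c2ccc(O)cc2)c1-c1ccc(O)cc1 | intermediate
14 | 2,5-bis(3,5-dibromo-4-hydroxybenzoyl)-3,4-bis(3,5-dibromo-4-hydroxyphenyl)-1H-pyrrole | O=C(c1cc(Br)c(O)c(Br)c1)c1[nH]c(C(=O)c2cc(Br)c(O)c(Br)c2)c(-c2cc(Br)c(O)c(Br)c2)c1-c1cc(Br)c(O)c(Br)c1 | target

## Step count and risk

Total steps: 7. Longest linear sequence: 7 steps (1 to 14; 6 and 8 are purchased).

**Step 5 (key step).** The terminal bis(ynone) may oligomerise or decompose on heating before both arms have reacted. The silyl enol ether terminus of the diene may add in open-chain Mukaiyama–Michael fashion without ring closure. The second cycloaddition may lag, leaving mono-annulated material.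
Fallback: this sets out from amide 5 and forms the ketone–aryl bonds directly. Addition of 4-MeOC6H4MgBr (THF, 0 °C → rt) to both Weinreb amides should give 2,5-bis(4-methoxybenzoyl)-3,4-bis(4-methoxyphenyl)-1-{[2-(trimethylsilyl)ethoxy]methyl}pyrrole F1. Treatment with BBr3 in CH2Cl2 followed by aqueous NH3 would then cleave all four methyl ethers and the SEM group through the N-hydroxymethyl compound 12. The route is rejoined at 13.

**Step 4.** Conjugate addition of the liberated N,O-dimethylhydroxylamine to the ynone during the quench, or incomplete addition at the second hindered amide, would erode the yield. The terminal ynone may also suffer base-induced self-condensation if the quench is slow.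
Fallback: this sets out from 5 and changes the oxidation-state order. Reduction with i-Bu2AlH (THF, −78 °C) should give 3,4-bis(4-methoxyphenyl)-1-{[2-(trimethylsilyl)ethoxy]methyl}pyrrole-2,5-dicarbaldehyde F2. HC≡CMgBr then adds to give 1,1'-[3,4-bis(4-methoxyphenyl)-1-{[2-(trimethylsilyl)ethoxy]methyl}pyrrole-2,5-diyl]bis(prop-2-yn-1-ol) F3, used crude because pyrrolyl carbinols ionise easily. Oxidation with MnO2 in CH2Cl2 returns to the route at 7 under neutral conditions, with no amine present.

**Step 6.** Fragmentation of the SEM group under BBr3 may stop at a stable N-substituted stage. The released formaldehyde may hydroxymethylate the electron-rich phenol rings before it is trapped.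
Fallback: this sets out from 11 and removes the nitrogen group by a different mechanism before demethylation. n-Bu4NF with ethylenediamine in THF at reflux (fluoride attack on silicon, the diamine trapping formaldehyde) should give 2,5-bis(4-hydroxybenzoyl)-3,4-bis(4-methoxyphenyl)-1H-pyrrole F4. BBr3 in CH2Cl2 then cleaves only the two methyl ethers, and the route is rejoined at 13.

**Step 7.** Partly brominated phenols may precipitate and stall the eightfold substitution, giving inseparable mixtures. Excess bromine may oxidise the electron-rich phenols.
Fallback: this sets out from 11 and stages the bromination as two fourfold operations on purifiable intermediates. Br2 (4 equiv) in AcOH should first brominate the two free phenol rings to give 2,5-bis(3,5-dibromo-4-hydroxybenzoyl)-3,4-bis(4-methoxyphenyl)-1-{[2-(trimethylsilyl)ethoxy]methyl}pyrrole F5; any early bromination ortho to a methoxy group is at a position that is wanted anyway. BBr3 followed by aqueous NH3 would then give, through 1-(hydroxymethyl)-2,5-bis(3,5-dibromo-4-hydroxybenzoyl)-3,4-bis(4-hydroxyphenyl)pyrrole F6, the tetrabromide 2,5-bis(3,5-dibromo-4-hydroxybenzoyl)-3,4-bis(4-hydroxyphenyl)-1H-pyrrole F7. A second treatment with Br2 (4 equiv) in AcOH completes the bromination and arrives at 14.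

## Further compounds

F1 | step 5 | 2,5-bis(4-methoxybenzoyl)-3,4-bis(4-methoxyphenyl)-1-{[2-(trimethylsilyl)ethoxy]methyl}pyrrole | COc1ccc(cc1)C(=O)c1c(-c2ccc(OC)cc2)c(-c2ccc(OC)cc2)c(C(=O)c2ccc(OC)cc2)n1COCC[Si](C)(C)C
F2 | step 4 | 3,4-bis(4-methoxyphenyl)-1-{[2-(trimethylsilyl)ethoxy]methyl}pyrrole-2,5-dicarbaldehyde | O=Cc1c(-c2ccc(OC)cc2)c(-c2ccc(OC)cc2)c(C=O)n1COCC[Si](C)(C)C
F3 | step 4 | 1,1'-[3,4-bis(4-methoxyphenyl)-1-{[2-(trimethylsilyl)ethoxy]methyl}pyrrole-2,5-diyl]bis(prop-2-yn-1-ol) (diastereomer mixture) | C#CC(O)c1c(-c2ccc(OC)cc2)c(-c2ccc(OC)cc2)c(C(O)C#C)n1COCC[Si](C)(C)C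
F4 | step 6 | 2,5-bis(4-hydroxybenzoyl)-3,4-bis(4-methoxyphenyl)-1H-pyrrole | O=C(c1ccc(O)cc1)c1[nH]c(C(=O)c2ccc(O)cc2)c(-c2ccc(OC)cc2)c1-c1ccc(OC)cc1
F5 | step 7 | 2,5-bis(3,5-dibromo-4-hydroxybenzoyl)-3,4-bis(4-methoxyphenyl)-1-{[2-(trimethylsilyl)ethoxy]methyl}pyrrole | O=C(c1cc(Br)c(O)c(Br)c1)c1c(-c2ccc(OC)cc2)c(-c2ccc(OC)cc2)c(C(=O)c2cc(Br)c(O)c(Br)c2)n1COCC[Si](C)(C)C
F6 | step 7 | 1-(hydroxymethyl)-2,5-bis(3,5-dibromo-4-hydroxybenzoyl)-3,4-bis(4-hydroxyphenyl)pyrrole | O=C(c1cc(Br)c(O)c(Br)c1)c1c(-c2ccc(O)cc2)c(-c2ccc(O)cc2)c(C(=O)c2cc(Br)c(O)c(Br)c2)n1CO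
F7 | step 7 | 2,5-bis(3,5-dibromo-4-hydroxybenzoyl)-3,4-bis(4-hydroxyphenyl)-1H-pyrrole | O=C(c1cc(Br)c(O)c(Br)c1)c1[nH]c(C(=O)c2cc(Br)c(O)c(Br)c2)c(-c2ccc(O)cc2)c1-c1ccc(O)cc1
A1 | alternative 1 | 2-amino-1,3-bis(4-methoxyphenyl)propane-1,3-dione | COc1ccc(cc1)C(=O)C(N)C(=O)c1ccc(OC)cc1
A2 | alternative 1 | 1,3-bis(4-methoxyphenyl)propane-1,2-dione | COc1ccc(CC(=O)C(=O)c2ccc(OC)cc2)cc1
A3 | alternative 1 | 2,5-bis(4-methoxybenzoyl)-3,4-bis(4-methoxyphenyl)-1H-pyrrole | COc1ccc(cc1)C(=O)c1[nH]c(C(=O)c2ccc(OC)cc2)c(-c2ccc(OC)cc2)c1-c1ccc(OC)cc1
A4 | alternative 2 | tert-butyl 2,5-diiodo-3,4-bis(4-methoxyphenyl)pyrrole-1-carboxylate | COc1ccc(cc1)-c1c(I)n(C(=O)OC(C)(C)C)c(I)c1-c1ccc(OC)cc1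
A5 | alternative 2 | 4-methoxyphenylboronic acid | COc1ccc(cc1)B(O)O
A6 | alternative 2 | tert-butyl 2,5-bis(4-methoxybenzoyl)-3,4-bis(4-methoxyphenyl)pyrrole-1-carboxylate | COc1ccc(cc1)C(=O)c1c(-c2ccc(OC)cc2)c(-c2ccc(OC)cc2)c(C(=O)c2ccc(OC)cc2)n1C(=O)OC(C)(C)C
A7 | alternative 3 | 4,4'-dimethoxybenzil | COc1ccc(cc1)C(=O)C(=O)c1ccc(OC)cc1
A8 | alternative 3 | N-(4-methoxybenzyl)bis(4-methoxyphenacyl)amine | COc1ccc(CN(CC(=O)c2ccc(OC)cc2)CC(=O)c2ccc(OC)cc2)cc1
A9 | alternative 3 | 1-(4-methoxybenzyl)-2,5-bis(4-methoxybenzoyl)-3,4-bis(4-methoxyphenyl)pyrrole | COc1ccc(Cn2c(C(=O)c3ccc(OC)cc3)c(-c3ccc(OC)cc3)c(-c3ccc(OC)cc3)c2C(=O)c2ccc(OC)cc2)cc1
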